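Everything rests on cutting ring A at C4–C5 and C2–C3, the retron of a Danheiser benzannulation. The feature exploited is the ring A pattern itself. C5–OH and C3–OMe sit meta to each other, the C4 benzyl carbon lies between them, and C6 is the only CH. One heating operation joins a vinylketene to a methyl ynol ether and closes the pentasubstituted ring. It leaves one oxygen as OH and the other as OMe, so no selective methylation is needed. The precursor is a 2-benzyl-3-phenethylcyclobut-2-enone that supplies C5, C2, C1 and C6. A 3-aryl-1-methoxypropyne supplies C4 and C3. The same ynol ether is also the source of the cyclobutenone, and benzyl ethers mask the three outer phenols.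

Key step: step 6

Remark: ring A is numbered from the carbon holding the two-carbon tether to ring B (C1), then the benzylated C2, the methoxy carbon C3, the benzylated C4, the hydroxy carbon C5 and the unsubstituted C6. Alkyne 4 is made on a scale that feeds both step 2 and step 6.

Step 1
Reactants: 1 chloroacetaldehyde dimethyl acetal; 2 4-benzyloxybenzyl chloride
Product: 4 1-methoxy-3-(4-benzyloxyphenyl)prop-1-yne, via lithium methoxyacetylide 3 (not isolated)
Conditions: Et2NH, n-BuLi (3.1 equiv each), THF, 0 °C; 1, 0 °C; then 2 (0.6 equiv), DMPU, −78 °C → rt; NaHCO3 work-up, Et3N-deactivated silica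
Reagents that add atoms: none
Why: The amide base takes 1 through two eliminations (loss of MeOH, then of HCl) and a deprotonation to acetylide 3, and SN2 alkylation of a lithium alkoxyacetylide by a reactive benzylic halide in THF–DMPU is a standard acetylide alkylation, with 3 kept in excess so that it outruns the amine and methoxide also present.

Step 2
Reactants: 4 1-methoxy-3-(4-benzyloxyphenyl)prop-1-yne; 5 acetone
Product: 7 2-(4-benzyloxybenzyl)-3-methoxycyclobut-2-en-1-one, via ketene 6 (not isolated)
Conditions: 5, 700–750 °C (ketene generator, N2 stream); gas passed into 4, CH2Cl2, 0 °C → rt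
Reagents that add atoms: none
Why: Thermal ketene–alkoxyalkyne [2+2] cycloaddition, in which the oxygen-polarised alkyne attacks the ketene carbonyl carbon through its benzyl-bearing carbon, so the ring should form only as the 2-benzyl-3-methoxy vinylogous ester.

Step 3
Reactants: 8 2-(3-hydroxyphenyl)ethanol
Product: 9 2-(3-benzyloxyphenyl)ethanol
Conditions: BnBr, K2CO3, DMF, rt
Reagents that add atoms: benzyl bromide, BrCc1ccccc1
Why: Williamson ether synthesis in which K2CO3 ionises only the phenol, so the primary alcohol stays free.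

Step 4
Reactants: 9 2-(3-benzyloxyphenyl)ethanol
Product: 10 1-benzyloxy-3-(2-iodoethyl)benzene
Conditions: I2, PPh3, imidazole, CH2Cl2, 0 °C → rt
Reagents that add atoms: iodine, [I][I]
Why: Appel-type iodination, in which iodide displaces the alkoxyphosphonium ion of an unhindered primary alcohol by SN2 and the aryl benzyl ether is untouched.

Step 5
Reactants: 10 1-benzyloxy-3-(2-iodoethyl)benzene; 7 2-(4-benzyloxybenzyl)-3-methoxycyclobut-2-en-1-one
Product: 13 2-(4-benzyloxybenzyl)-3-[2-(3-benzyloxyphenyl)ethyl]cyclobut-2-en-1-one, via 2-(3-benzyloxyphenyl)ethyllithium 11 (not isolated), via tertiary cyclobutenol 12 (not isolated)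
Conditions: t-BuLi (2.1 equiv), Et2O–pentane, −78 °C; 7, THF, −78 °C; then 1 M HCl, 0 °C → rt
Reagents that add atoms: water, O
Why: Iodine–lithium exchange outpaces any attack on the benzyl ether at −78 °C, the primary alkyllithium adds 1,2 to the vinylogous ester (enolisation would need an antiaromatic cyclobutadienolate), and acid ionises racemic carbinol 12 and hydrolyses the methoxyallyl cation, a Stork–Danheiser-type carbonyl transposition that erases the carbinol stereocentre.

Step 6
Reactants: 13 2-(4-benzyloxybenzyl)-3-[2-(3-benzyloxyphenyl)ethyl]cyclobut-2-en-1-one; 4 1-methoxy-3-(4-benzyloxyphenyl)prop-1-yne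
Product: 18 tri-O-benzyl bulbocodin C [2,4-bis(4-benzyloxybenzyl)-5-[2-(3-benzyloxyphenyl)ethyl]-3-methoxyphenol], via vinylketene 14 (not isolated), via 4-vinylcyclobutenone 15 (not isolated), via dienylketene 16 (not isolated), via cyclohexadienone 17 (not isolated)
Conditions: 4 (1.5–2 equiv), toluene (0.5 M), sealed tube, 110 °C, then 150 °C
Reagents that add atoms: none
Why: Thermal 4π electrocyclic opening of 13 breaks its C(=O)–CH2 bond to give vinylketene 14, whose ketene C=C undergoes a [2+2] cycloaddition with 4 to give 4-vinylcyclobutenone 15 (new bonds C4–C5 and C2–C3). A second 4π opening cleaves the old C5–C2 bond to dienylketene 16, ring A then closes by a disrotatory 6π electrocyclisation between ketene carbon C5 and terminal methylene C6, and dienone 17 tautomerises to phenol 18. This is the Danheiser benzannulation of cyclobutenones with alkynyl ethers, a known entry to resorcinol monoethers. The one selectivity needed is the orientation of the [2+2]: donation from the methoxy oxygen makes the benzyl-bearing alkyne carbon the nucleophile, it attacks the electrophilic ketene carbon, and the C4 benzyl therefore lands between C5–OH and C3–OMe. Opening of 15 is reversible, so only the geometry of 16 that holds the ketene and vinyl groups cis is drained by the irreversible aromatisation. No stereocentre survives (the quaternary carbon of 15 is transient), and a methyl ynol ether has no β-hydrogen, so it cannot be lost by retro-ene fragmentation at these temperatures.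

Step 7
Reactants: 18 tri-O-benzyl bulbocodin C
Product: 19 bulbocodin C [2,4-bis(4-hydroxybenzyl)-5-[2-(3-hydroxyphenyl)ethyl]-3-methoxyphenol]
Conditions: H2 (1 atm), Pd/C, EtOAc–MeOH, rt
Reagents that add atoms: none
Why: Catalytic hydrogenolysis cleaves the three benzylic C–O bonds, whereas the diarylmethane and bibenzyl C–C bonds, the aryl methyl ether and the arenes are inert under one atmosphere of hydrogen.

Compound list
1 | chloroacetaldehyde dimethyl acetal (2-chloro-1,1-dimethoxyethane) | COC(CCl)OC | starting material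
2 | 4-benzyloxybenzyl chloride | ClCc1ccc(OCc2ccccc2)cc1 | starting material
3 | lithium methoxyacetylide (formed in the flask) | [Li]C#COC | intermediate
4 | 1-methoxy-3-(4-benzyloxyphenyl)prop-1-yne | COC#CCc1ccc(OCc2ccccc2)cc1 | intermediate
5 | acetone | CC(C)=O | starting material
6 | ketene (gas stream, not collected) | C=C=O | intermediate
7 | 2-(4-benzyloxybenzyl)-3-methoxycyclobut-2-en-1-one | COC1=C(Cc2ccc(OCc3ccccc3)cc2)C(=O)C1 | intermediate
8 | 2-(3-hydroxyphenyl)ethanol | OCCc1cccc(O)c1 | starting material
9 | 2-(3-benzyloxyphenyl)ethanol | OCCc1cccc(OCc2ccccc2)c1 | intermediate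
10 | 1-benzyloxy-3-(2-iodoethyl)benzene | ICCc1cccc(OCc2ccccc2)c1 | intermediate
11 | 2-(3-benzyloxyphenyl)ethyllithium (formed in the flask) | [Li]CCc1cccc(OCc2ccccc2)c1 | intermediate
12 | 1-[2-(3-benzyloxyphenyl)ethyl]-2-(4-benzyloxybenzyl)-3-methoxycyclobut-2-en-1-ol (racemic, formed in the flask) | COC1=C(Cc2ccc(OCc3ccccc3)cc2)C(O)(CCc2cccc(OCc3ccccc3)c2)C1 | intermediate
13 | 2-(4-benzyloxybenzyl)-3-[2-(3-benzyloxyphenyl)ethyl]cyclobut-2-en-1-one | O=C1CC(CCc2cccc(OCc3ccccc3)c2)=C1Cc1ccc(OCc2ccccc2)cc1 | intermediate
14 | vinylketene: 2-(4-benzyloxybenzyl)-5-(3-benzyloxyphenyl)-3-methylenepent-1-en-1-one (formed in the flask) | O=C=C(Cc1ccc(OCc2ccccc2)cc1)C(=C)CCc1cccc(OCc2ccccc2)c1 | intermediate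
15 | 2,4-bis(4-benzyloxybenzyl)-4-[4-(3-benzyloxyphenyl)but-1-en-2-yl]-3-methoxycyclobut-2-en-1-one (racemic, formed in the flask) | O=C1C(Cc2ccc(OCc3ccccc3)cc2)=C(OC)C1(Cc1ccc(OCc2ccccc2)cc1)C(=C)CCc1cccc(OCc2ccccc2)c1 | intermediate
16 | dienylketene, ketene and vinyl groups cis on the central C=C (formed in the flask) | O=C=C(Cc1ccc(OCc2ccccc2)cc1)/C(OC)=C(Cc1ccc(OCc2ccccc2)cc1)\C(=C)CCc1cccc(OCc2ccccc2)c1 | intermediate
17 | 2,4-bis(4-benzyloxybenzyl)-5-[2-(3-benzyloxyphenyl)ethyl]-3-methoxycyclohexa-2,4-dien-1-one (formed in the flask) | O=C1CC(CCc2cccc(OCc3ccccc3)c2)=C(Cc2ccc(OCc3ccccc3)cc2)C(OC)=C1Cc1ccc(OCc2ccccc2)cc1 | intermediate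
18 | tri-O-benzyl bulbocodin C, free C5 phenol | COc1c(Cc2ccc(OCc3ccccc3)cc2)c(O)cc(CCc2cccc(OCc3ccccc3)c2)c1Cc1ccc(OCc2ccccc2)cc1 | intermediate
19 | bulbocodin C | COc1c(Cc2ccc(O)cc2)c(O)cc(CCc2cccc(O)c2)c1Cc1ccc(O)cc1 | target

Total step count: 7. Longest linear sequence: 5 steps (steps 1, 2, 5, 6, 7, or equally steps 3, 4, 5, 6, 7).

Steps most likely to fail

**Step 6.** Capture of the fully substituted vinylketene by an internal methyl ynol ether may be slower than three competing processes: re-closure of the vinylketene, its dimerisation, and its acylation of phenol already formed.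
- The fallback sets out from 13 and 2 and comes back to the route at 19. It keeps the cyclobutenone, replaces the alkyne with a more nucleophilic siloxyalkyne, and installs the methyl group afterwards.
- Chloride 2 and ethynylmagnesium bromide (CuBr cat., THF) should give 3-(4-benzyloxyphenyl)prop-1-yne F1.
- Deprotonation with n-BuLi and oxidation with lithium tert-butyl peroxide lead to lithium 3-(4-benzyloxyphenyl)prop-1-yn-1-olate F2. Trapping with TIPSOTf gives 1-(triisopropylsiloxy)-3-(4-benzyloxyphenyl)prop-1-yne F3.
- Heating F3 with 13 in toluene should give, by the same cascade and the same regiochemistry, 2,4-bis(4-benzyloxybenzyl)-5-[2-(3-benzyloxyphenyl)ethyl]-3-(triisopropylsiloxy)phenol F4.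
- Benzylation of the C5 hydroxyl (BnBr, K2CO3, DMF) gives the C5 benzyl ether C3 silyl ether F5.
- Fluoride-induced desilylation in the presence of MeI (CsF, DMF) gives tetra-O-benzyl bulbocodin C F6.
- Hydrogenolysis of F6 over Pd/C ends at 19.

**Step 2.** Ketene may dimerise or oligomerise faster than the internal ynol ether captures it. Traces of acid in the gas stream may also hydrate the ynol ether.
- The fallback sets out from 4 and comes back at 7.
- Dichloroketene F7 is far more electrophilic. It is generated in the flask under basic conditions from dichloroacetyl chloride and Et3N in Et2O.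
- F7 should add to 4 with the same orientation to give 2-(4-benzyloxybenzyl)-4,4-dichloro-3-methoxycyclobut-2-en-1-one F8.
- Reductive dechlorination of F8 with Zn, AcOH and TMEDA in EtOH gives 7.

**Step 1.** Three processes may erode the alkylation: N-benzylation of the liberated diethylamine, O-benzylation of methoxide, and base-induced propargyl-to-allenyl isomerisation.
- The fallback sets out from 2 and comes back at 4. It replaces the SN2 step with a cross-coupling of a far less basic acetylide made without amine or alkoxide.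
- Trichloroethylene and KOMe in THF give (E)-1,2-dichloro-1-methoxyethene F9.
- Two equivalents of n-BuLi convert F9 to 3, and ZnCl2 turns 3 into (methoxyethynyl)zinc chloride F10.
- A Negishi benzyl–alkynyl coupling of F10 with 2 under PdCl2(DPEphos) catalysis in THF gives 4.

Further compounds
F1 | step 6 | 3-(4-benzyloxyphenyl)prop-1-yne | C#CCc1ccc(OCc2ccccc2)cc1
F2 | step 6 | lithium 3-(4-benzyloxyphenyl)prop-1-yn-1-olate | [Li]OC#CCc1ccc(OCc2ccccc2)cc1
F3 | step 6 | 1-(triisopropylsiloxy)-3-(4-benzyloxyphenyl)prop-1-yne | CC(C)[Si](OC#CCc1ccc(OCc2ccccc2)cc1)(C(C)C)C(C)C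
F4 | step 6 | 2,4-bis(4-benzyloxybenzyl)-5-[2-(3-benzyloxyphenyl)ethyl]-3-(triisopropylsiloxy)phenol | CC(C)[Si](Oc1c(Cc2ccc(OCc3ccccc3)cc2)c(O)cc(CCc2cccc(OCc3ccccc3)c2)c1Cc1ccc(OCc2ccccc2)cc1)(C(C)C)C(C)C
F5 | step 6 | C5 benzyl ether C3 silyl ether | CC(C)[Si](Oc1c(Cc2ccc(OCc3ccccc3)cc2)c(OCc2ccccc2)cc(CCc2cccc(OCc3ccccc3)c2)c1Cc1ccc(OCc2ccccc2)cc1)(C(C)C)C(C)C
F6 | step 6 | tetra-O-benzyl bulbocodin C | COc1c(Cc2ccc(OCc3ccccc3)cc2)c(OCc2ccccc2)cc(CCc2cccc(OCc3ccccc3)c2)c1Cc1ccc(OCc2ccccc2)cc1
F7 | step 2 | dichloroketene | ClC(Cl)=C=O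
F8 | step 2 | 2-(4-benzyloxybenzyl)-4,4-dichloro-3-methoxycyclobut-2-en-1-one | COC1=C(Cc2ccc(OCc3ccccc3)cc2)C(=O)C1(Cl)Cl
F9 | step 1 | (E)-1,2-dichloro-1-methoxyethene | CO/C(Cl)=C\Cl
F10 | step 1 | (methoxyethynyl)zinc chloride | COC#C[Zn]Cl
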